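**Plan**
- Retrosynthesis: ring C is cut at O1–C8a and C4–C4a (aryne annulation). The open chain is then cut at the ketone–CH2 bond of a β-keto Weinreb amide (Claisen condensation with a ring B ester). Ring B is traced back through its side-chain oxygenation, its aryl–prenyl bond and its chromene ring to a bromophenol ester.
- Enabling feature: in ring C the chain O1–C2–C3–C4 ends in a nucleophilic oxygen and an acyl carbon, and these ends sit on the adjacent carbons C8a and C4a of the resorcinol-type ring A. The C8a oxygen of that resorcinol can be spent as the triflate leaving group of a C4a≡C8a aryne. A chlorine at C5, removed later, polarises the aryne so that O1 enters at C8a.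
- Forward order: chromene ring of ring B (step 2), side chain (steps 3–6), β-silyloxy amide (steps 7–9); ring A aryne precursor (steps 10–14); ring C closes last (step 15); dechlorination and deprotection finish.
- Stereochemistry: the side-chain (R)-carbinol comes from Shi epoxidation and a syn-eliminative epoxide opening. C2 (S) comes from Noyori asymmetric transfer hydrogenation and is carried through the annulation with its C–O bond intact.

Key step: step 15

Remark: the target is read from its SMILES as (2S) at C2 of ring C and (R) at the side-chain carbinol; flavanone numbering (O1, C2–C4, C4a, C5–C8, C8a) is used for the target and for ring A; compounds 1, 2, 6, 11, 16 and 19 are taken as purchasable.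

Step 1
Reactants: 1 methyl 3-bromo-4-hydroxybenzoate; 2 3-chloro-3-methylbut-1-yne
Product: 3 methyl 3-bromo-4-[(2-methylbut-3-yn-2-yl)oxy]benzoate
Conditions: K2CO3, KI (cat.), CuI (cat.), acetone, reflux
Reagents that add atoms: none
Why: Copper-assisted Williamson-type O-alkylation of the phenoxide with the tertiary propargylic chloride is the standard entry to aryl 1,1-dimethylpropargyl ethers, and ester and aryl bromide are inert.

Step 2
Reactants: 3 methyl 3-bromo-4-[(2-methylbut-3-yn-2-yl)oxy]benzoate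
Product: 5 methyl 8-bromo-2,2-dimethyl-2H-chromene-6-carboxylate, via allenyl phenol 4 (not isolated)
Conditions: N,N-diethylaniline, 190 °C
Reagents that add atoms: none
Why: Aromatic propargyl Claisen rearrangement to the only free ortho carbon, tautomerisation to 4, 1,5-hydrogen shift and oxa-6π electrocyclisation should give the 2,2-dimethylchromene, the bromine blocking the other ortho position.

Step 3
Reactants: 5 methyl 8-bromo-2,2-dimethyl-2H-chromene-6-carboxylate; 6 tributyl(3-methylbut-2-en-1-yl)stannane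
Product: 7 methyl 2,2-dimethyl-8-(3-methylbut-2-en-1-yl)-2H-chromene-6-carboxylate
Conditions: Pd(PPh3)4 (5 mol%), DMF, 100 °C
Reagents that add atoms: none
Why: Stille coupling, in which reductive elimination from the aryl(η3-prenyl)palladium intermediate at the less substituted allyl terminus should give the linear prenyl arene while ester and chromene alkene survive.

Step 4
Reactants: 7 methyl 2,2-dimethyl-8-(3-methylbut-2-en-1-yl)-2H-chromene-6-carboxylate
Product: 8 methyl 8-{[(2R)-3,3-dimethyloxiran-2-yl]methyl}-2,2-dimethyl-2H-chromene-6-carboxylate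
Conditions: D-fructose-derived Shi ketone (1,2:4,5-di-O-isopropylidene-β-D-erythro-2,3-hexodiulo-2,6-pyranose, 30 mol%), KHSO5 (as the triple salt 2KHSO5·KHSO4·K2SO4), K2CO3, Bu4NHSO4 (cat.), MeCN/dimethoxymethane/aq. Na2B4O7 buffer (pH 10.5), 0 °C
Reagents that add atoms: potassium peroxymonosulfate, [K+].[O-]S(=O)(=O)OO
Why: Shi epoxidation, in which the chiral dioxirane attacks the electron-rich trisubstituted prenyl alkene through the spiro transition state that sets (R) at the secondary epoxide carbon, while the cis-disubstituted chromene alkene on an ester-bearing ring is a poor substrate for this ketone and should react far more slowly.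

Step 5
Reactants: 8 methyl 8-{[(2R)-3,3-dimethyloxiran-2-yl]methyl}-2,2-dimethyl-2H-chromene-6-carboxylate
Product: 9 methyl 8-[(2R)-2-hydroxy-3-methylbut-3-en-1-yl]-2,2-dimethyl-2H-chromene-6-carboxylate
Conditions: diethylaluminium 2,2,6,6-tetramethylpiperidide (from Et2AlCl and lithium 2,2,6,6-tetramethylpiperidide), toluene, 0 °C; aq. work-up
Reagents that add atoms: none
Why: Base-promoted epoxide-to-allylic-alcohol isomerisation, in which aluminium binds the epoxide oxygen, the C–O bond at the tertiary carbon breaks and the hindered amide removes a syn methyl proton in a cyclic transition state, so the secondary C–O bond keeps its (R) configuration and the non-enolisable aryl ester is not attacked.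

Step 6
Reactants: 9 methyl 8-[(2R)-2-hydroxy-3-methylbut-3-en-1-yl]-2,2-dimethyl-2H-chromene-6-carboxylate
Product: 10 methyl 8-[(2R)-2-{[tert-butyl(dimethyl)silyl]oxy}-3-methylbut-3-en-1-yl]-2,2-dimethyl-2H-chromene-6-carboxylate
Conditions: TBSCl, imidazole, DMF, rt
Reagents that add atoms: tert-butyldimethylsilyl chloride, CC(C)(C)[Si](C)(C)Cl
Why: Standard silylation of the secondary allylic alcohol gives an ether that should withstand enolates, formic acid and CsF and fall in the final acid step.

Step 7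
Reactants: 10 methyl 8-[(2R)-2-{[tert-butyl(dimethyl)silyl]oxy}-3-methylbut-3-en-1-yl]-2,2-dimethyl-2H-chromene-6-carboxylate; 11 N-methoxy-N-methylacetamide
Product: 13 3-{8-[(2R)-2-{[tert-butyl(dimethyl)silyl]oxy}-3-methylbut-3-en-1-yl]-2,2-dimethyl-2H-chromen-6-yl}-N-methoxy-N-methyl-3-oxopropanamide, via lithium enolate 12 (not isolated)
Conditions: LiN(iPr)2 (3 equiv), 11 (3 equiv), THF, −78 °C; then 10, −78 to 0 °C; aq. NH4Cl
Reagents that add atoms: none
Why: Crossed Claisen condensation of the amide enolate with the non-enolisable aryl ester, driven by deprotonation of the β-keto amide as it forms, with silyl ether and alkenes inert to the enolate.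

Step 8
Reactants: 13 3-{8-[(2R)-2-{[tert-butyl(dimethyl)silyl]oxy}-3-methylbut-3-en-1-yl]-2,2-dimethyl-2H-chromen-6-yl}-N-methoxy-N-methyl-3-oxopropanamide
Product: 14 (3S)-3-{8-[(2R)-2-{[tert-butyl(dimethyl)silyl]oxy}-3-methylbut-3-en-1-yl]-2,2-dimethyl-2H-chromen-6-yl}-3-hydroxy-N-methoxy-N-methylpropanamide
Conditions: RuCl[(S,S)-TsDPEN](p-cymene) (2 mol%), HCO2H/Et3N (5:2), DMF, 40 °C
Reagents that add atoms: none
Why: Noyori asymmetric transfer hydrogenation, in which the (S,S)-catalyst should deliver hydride to the aryl ketone face that gives the (S)-carbinol (aryl against alkyl discrimination as for acetophenone) without reducing alkenes, amide or silyl ether.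

Step 9
Reactants: 14 (3S)-3-{8-[(2R)-2-{[tert-butyl(dimethyl)silyl]oxy}-3-methylbut-3-en-1-yl]-2,2-dimethyl-2H-chromen-6-yl}-3-hydroxy-N-methoxy-N-methylpropanamide
Product: 15 (3S)-3-{8-[(2R)-2-{[tert-butyl(dimethyl)silyl]oxy}-3-methylbut-3-en-1-yl]-2,2-dimethyl-2H-chromen-6-yl}-N-methoxy-N-methyl-3-[(trimethylsilyl)oxy]propanamide
Conditions: TMSCl, imidazole, CH2Cl2, 0 °C
Reagents that add atoms: chlorotrimethylsilane, C[Si](C)(C)Cl
Why: Routine O-silylation removes the only acidic proton of the annulation partner and gives an ether that fluoride cleaves to the alkoxide in the flask in which the aryne is formed.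

Step 10
Reactants: 16 5-chlorobenzene-1,3-diol
Product: 17 3-chloro-5-(methoxymethoxy)phenol
Conditions: NaH (1 equiv), MOMCl (1 equiv), DMF, 0 °C
Reagents that add atoms: chloromethyl methyl ether, COCCl
Why: Statistical mono-etherification of the symmetric diol, with diol and bis-ether separable and recyclable, differentiates the future C7 oxygen (kept) from the future C8a oxygen (to be spent).

Step 11
Reactants: 17 3-chloro-5-(methoxymethoxy)phenol
Product: 18 3-chloro-5-(methoxymethoxy)phenyl N-(propan-2-yl)carbamate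
Conditions: iPrNCO, Et3N (cat.), CH2Cl2, rt
Reagents that add atoms: isopropyl isocyanate, CC(C)N=C=O
Why: Amine-catalysed addition of the phenol to the isocyanate installs a strong ortho-directing group that can later be removed under mild basic conditions.

Step 12
Reactants: 18 3-chloro-5-(methoxymethoxy)phenyl N-(propan-2-yl)carbamate; 19 1-bromo-3-methylbut-2-ene
Product: 23 5-chloro-3-(methoxymethoxy)-2-(3-methylbut-2-en-1-yl)phenyl N-(propan-2-yl)carbamate, via N-silyl carbamate 20 (not isolated), via aryllithium 21 (not isolated), via N-silyl prenyl carbamate 22 (not isolated)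
Conditions: TBSOTf, TMEDA, Et2O, 0 °C to rt; n-BuLi, TMEDA, −78 °C; CuBr·SMe2 (10 mol%), then 19, −78 to 0 °C; aq. NaHSO4
Reagents that add atoms: none
Why: Directed ortho-metalation of the transiently N-silylated carbamate (the bulky tert-butyldimethylsilyl group is chosen to survive the warming to 0 °C) at the ring carbon flanked by both oxygen directing groups, then copper-catalysed allylation at the primary carbon of prenyl bromide, should place the prenyl group on the future C8, and the acidic work-up hydrolyses the N–Si bond.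

Step 13
Reactants: 23 5-chloro-3-(methoxymethoxy)-2-(3-methylbut-2-en-1-yl)phenyl N-(propan-2-yl)carbamate
Product: 27 3-chloro-5-(methoxymethoxy)-6-(3-methylbut-2-en-1-yl)-2-(trimethylsilyl)phenyl N-(propan-2-yl)carbamate, via N-trimethylsilyl carbamate 24 (not isolated), via aryllithium 25 (not isolated), via N-silyl aryl silane 26 (not isolated)
Conditions: TMSOTf, TMEDA, Et2O, 0 °C to rt; n-BuLi, TMEDA, −78 °C; TMSCl, −78 °C to rt; aq. NaHSO4
Reagents that add atoms: chlorotrimethylsilane, C[Si](C)(C)Cl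
Why: After transient N-trimethylsilylation, which suffices here because the anion is quenched at −78 °C, a second directed ortho-metalation can only occur at the remaining position ortho to the carbamate, which chlorine acidifies further, and C-silylation at −78 °C precedes loss of LiCl or anionic Fries rearrangement, the labile N–Si bond being hydrolysed on work-up.

Step 14
Reactants: 27 3-chloro-5-(methoxymethoxy)-6-(3-methylbut-2-en-1-yl)-2-(trimethylsilyl)phenyl N-(propan-2-yl)carbamate
Product: 29 3-chloro-5-(methoxymethoxy)-6-(3-methylbut-2-en-1-yl)-2-(trimethylsilyl)phenyl trifluoromethanesulfonate, via silyl phenol 28 (not isolated)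
Conditions: Et2NH, DBU, MeCN, 40 °C; then PhNTf2, rt
Reagents that add atoms: N-phenylbis(trifluoromethanesulfonimide), O=S(=O)(N(c1ccccc1)S(=O)(=O)C(F)(F)F)C(F)(F)F
Why: E1cB cleavage of the N–H carbamate (isocyanate trapped by Et2NH) is insensitive to the two flanking groups, and triflation of the phenoxide in the same flask gives the ortho-silylaryl triflate.

Step 15
Reactants: 15 (3S)-3-{8-[(2R)-2-{[tert-butyl(dimethyl)silyl]oxy}-3-methylbut-3-en-1-yl]-2,2-dimethyl-2H-chromen-6-yl}-N-methoxy-N-methyl-3-[(trimethylsilyl)oxy]propanamide; 29 3-chloro-5-(methoxymethoxy)-6-(3-methylbut-2-en-1-yl)-2-(trimethylsilyl)phenyl trifluoromethanesulfonate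
Product: 32 (2S)-2-{8-[(2R)-2-{[tert-butyl(dimethyl)silyl]oxy}-3-methylbut-3-en-1-yl]-2,2-dimethyl-2H-chromen-6-yl}-5-chloro-7-(methoxymethoxy)-8-(3-methylbut-2-en-1-yl)-2,3-dihydro-4H-chromen-4-one, via aryne 30 (not isolated), via tetrahedral adduct 31 (not isolated)
Conditions: CsF, 18-crown-6 (cat.), THF, 25–45 °C; then aq. NH4Cl
Reagents that add atoms: none
Why: Proposed new method: fluoride cleaves the O–SiMe3 bond of 15 to the caesium alkoxide and, at the C–SiMe3 bond of 29, expels triflate to give aryne 30; the alkoxide adds at the aryne carbon remote from chlorine (C8a, next to the prenyl-bearing C8), and the aryl anion so formed at C4a adds to the Weinreb carbonyl to give the tetrahedral adduct 31, which releases the ketone only on aqueous quench. The closest known reaction types are the fluoride-induced annulation of arynes with salicylates to xanthones (nucleophilic addition to the aryne, then intramolecular acyl substitution) and the Parham cyclisation of ortho-lithiated aryl ethers onto Weinreb amides; new here are the aliphatic silyl ether as oxygen nucleophile and the amide as acyl acceptor. Ring C closes as a formal [4+2] anionic annulation of the O1–C2–C3–C4 chain across C8a–C4a, the C–C bond forming by 6-exo-trig attack. No stereocentre is created: C2 keeps the (S) configuration of step 8 because its C–O bond is never broken, and adduct 31 masks C4 so that no enolate and no retro-oxa-Michael opening should scramble C2 in the basic medium. The selectivity needed is regioselectivity, secured by the C5 chlorine, whose inductive pull and distortion of the aryne direct the nucleophile to C8a and stabilise the C4a anion against the weak opposite bias of the C7 ether and C8 alkyl group. Chemoselectivity rests on the much faster cleavage of the trimethylsilyl than of the tert-butyldimethylsilyl ether by CsF and on the aprotic medium, which offers the aryl anion no proton source faster than the six-membered acyl addition.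

Step 16
Reactants: 32 (2S)-2-{8-[(2R)-2-{[tert-butyl(dimethyl)silyl]oxy}-3-methylbut-3-en-1-yl]-2,2-dimethyl-2H-chromen-6-yl}-5-chloro-7-(methoxymethoxy)-8-(3-methylbut-2-en-1-yl)-2,3-dihydro-4H-chromen-4-one
Product: 33 (2S)-2-{8-[(2R)-2-{[tert-butyl(dimethyl)silyl]oxy}-3-methylbut-3-en-1-yl]-2,2-dimethyl-2H-chromen-6-yl}-7-(methoxymethoxy)-8-(3-methylbut-2-en-1-yl)-2,3-dihydro-4H-chromen-4-one
Conditions: Pd(OAc)2 (5 mol%), XPhos (10 mol%), HCO2H (2 equiv), Et3N (3 equiv), 1,4-dioxane, 60 °C
Reagents that add atoms: none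
Why: Palladium-catalysed transfer hydrodechlorination (oxidative addition of zerovalent palladium into the C–Cl bond activated by the ortho carbonyl, formate-to-hydride exchange with loss of CO2, C–H reductive elimination) should remove the control element in a medium too weakly basic to open the flavanone and without reducing isolated alkenes.

Step 17
Reactants: 33 (2S)-2-{8-[(2R)-2-{[tert-butyl(dimethyl)silyl]oxy}-3-methylbut-3-en-1-yl]-2,2-dimethyl-2H-chromen-6-yl}-7-(methoxymethoxy)-8-(3-methylbut-2-en-1-yl)-2,3-dihydro-4H-chromen-4-one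
Product: 34 (2S)-7-hydroxy-2-{8-[(2R)-2-hydroxy-3-methylbut-3-en-1-yl]-2,2-dimethyl-2H-chromen-6-yl}-8-(3-methylbut-2-en-1-yl)-2,3-dihydro-4H-chromen-4-one (CNP0104040.1)
Conditions: HCl (1 M in MeOH), 0 °C to rt
Reagents that add atoms: none
Why: Acid-catalysed methanolysis (acetal exchange of the aryl methoxymethyl ether and solvolysis of the silyl ether) should free both hydroxyl groups in one operation without touching C2 or the carbinol centre.

**Compound list**
1 | methyl 3-bromo-4-hydroxybenzoate | COC(=O)c1ccc(O)c(Br)c1 | starting material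
2 | 3-chloro-3-methylbut-1-yne | CC(C)(Cl)C#C | starting material
3 | methyl 3-bromo-4-[(2-methylbut-3-yn-2-yl)oxy]benzoate | COC(=O)c1ccc(OC(C)(C)C#C)c(Br)c1 | intermediate
4 | methyl 3-bromo-4-hydroxy-5-(3-methylbuta-1,2-dien-1-yl)benzoate | COC(=O)c1cc(Br)c(O)c(C=C=C(C)C)c1 | intermediate (not isolated)
5 | methyl 8-bromo-2,2-dimethyl-2H-chromene-6-carboxylate | COC(=O)c1cc(Br)c2OC(C)(C)C=Cc2c1 | intermediate
6 | tributyl(3-methylbut-2-en-1-yl)stannane | CCCC[Sn](CCCC)(CCCC)CC=C(C)C | starting material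
7 | methyl 2,2-dimethyl-8-(3-methylbut-2-en-1-yl)-2H-chromene-6-carboxylate | COC(=O)c1cc(CC=C(C)C)c2OC(C)(C)C=Cc2c1 | intermediate
8 | methyl 8-{[(2R)-3,3-dimethyloxiran-2-yl]methyl}-2,2-dimethyl-2H-chromene-6-carboxylate | COC(=O)c1cc(C[C@H]2OC2(C)C)c2OC(C)(C)C=Cc2c1 | intermediate
9 | methyl 8-[(2R)-2-hydroxy-3-methylbut-3-en-1-yl]-2,2-dimethyl-2H-chromene-6-carboxylate | COC(=O)c1cc(C[C@@H](O)C(C)=C)c2OC(C)(C)C=Cc2c1 | intermediate
10 | methyl 8-[(2R)-2-{[tert-butyl(dimethyl)silyl]oxy}-3-methylbut-3-en-1-yl]-2,2-dimethyl-2H-chromene-6-carboxylate | COC(=O)c1cc(C[C@@H](O[Si](C)(C)C(C)(C)C)C(C)=C)c2OC(C)(C)C=Cc2c1 | intermediate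
11 | N-methoxy-N-methylacetamide | CON(C)C(C)=O | starting material
12 | lithium enolate of N-methoxy-N-methylacetamide | [Li]OC(=C)N(C)OC | intermediate (not isolated)
13 | 3-{8-[(2R)-2-{[tert-butyl(dimethyl)silyl]oxy}-3-methylbut-3-en-1-yl]-2,2-dimethyl-2H-chromen-6-yl}-N-methoxy-N-methyl-3-oxopropanamide | CON(C)C(=O)CC(=O)c1cc(C[C@@H](O[Si](C)(C)C(C)(C)C)C(C)=C)c2OC(C)(C)C=Cc2c1 | intermediate
14 | (3S)-3-{8-[(2R)-2-{[tert-butyl(dimethyl)silyl]oxy}-3-methylbut-3-en-1-yl]-2,2-dimethyl-2H-chromen-6-yl}-3-hydroxy-N-methoxy-N-methylpropanamide | CON(C)C(=O)C[C@H](O)c1cc(C[C@@H](O[Si](C)(C)C(C)(C)C)C(C)=C)c2OC(C)(C)C=Cc2c1 | intermediate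
15 | (3S)-3-{8-[(2R)-2-{[tert-butyl(dimethyl)silyl]oxy}-3-methylbut-3-en-1-yl]-2,2-dimethyl-2H-chromen-6-yl}-N-methoxy-N-methyl-3-[(trimethylsilyl)oxy]propanamide | CON(C)C(=O)C[C@H](O[Si](C)(C)C)c1cc(C[C@@H](O[Si](C)(C)C(C)(C)C)C(C)=C)c2OC(C)(C)C=Cc2c1 | intermediate
16 | 5-chlorobenzene-1,3-diol | Oc1cc(O)cc(Cl)c1 | starting material
17 | 3-chloro-5-(methoxymethoxy)phenol | COCOc1cc(O)cc(Cl)c1 | intermediate
18 | 3-chloro-5-(methoxymethoxy)phenyl N-(propan-2-yl)carbamate | COCOc1cc(Cl)cc(OC(=O)NC(C)C)c1 | intermediate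
19 | 1-bromo-3-methylbut-2-ene | CC(C)=CCBr | starting material
20 | 3-chloro-5-(methoxymethoxy)phenyl N-[tert-butyl(dimethyl)silyl]-N-(propan-2-yl)carbamate | COCOc1cc(Cl)cc(OC(=O)N(C(C)C)[Si](C)(C)C(C)(C)C)c1 | intermediate (not isolated)
21 | 2-lithio derivative of 20 (lithium on the ring carbon between the carbamate and methoxymethoxy oxygens) | COCOc1cc(Cl)cc(OC(=O)N(C(C)C)[Si](C)(C)C(C)(C)C)c1[Li] | intermediate (not isolated)
22 | 5-chloro-3-(methoxymethoxy)-2-(3-methylbut-2-en-1-yl)phenyl N-[tert-butyl(dimethyl)silyl]-N-(propan-2-yl)carbamate | COCOc1cc(Cl)cc(OC(=O)N(C(C)C)[Si](C)(C)C(C)(C)C)c1CC=C(C)C | intermediate (not isolated)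
23 | 5-chloro-3-(methoxymethoxy)-2-(3-methylbut-2-en-1-yl)phenyl N-(propan-2-yl)carbamate | COCOc1cc(Cl)cc(OC(=O)NC(C)C)c1CC=C(C)C | intermediate
24 | 5-chloro-3-(methoxymethoxy)-2-(3-methylbut-2-en-1-yl)phenyl N-(propan-2-yl)-N-(trimethylsilyl)carbamate | COCOc1cc(Cl)cc(OC(=O)N(C(C)C)[Si](C)(C)C)c1CC=C(C)C | intermediate (not isolated)
25 | 6-lithio derivative of 24 (lithium on the ring carbon between the carbamate oxygen and chlorine) | COCOc1cc(Cl)c([Li])c(OC(=O)N(C(C)C)[Si](C)(C)C)c1CC=C(C)C | intermediate (not isolated)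
26 | 3-chloro-5-(methoxymethoxy)-6-(3-methylbut-2-en-1-yl)-2-(trimethylsilyl)phenyl N-(propan-2-yl)-N-(trimethylsilyl)carbamate | COCOc1cc(Cl)c([Si](C)(C)C)c(OC(=O)N(C(C)C)[Si](C)(C)C)c1CC=C(C)C | intermediate (not isolated)
27 | 3-chloro-5-(methoxymethoxy)-6-(3-methylbut-2-en-1-yl)-2-(trimethylsilyl)phenyl N-(propan-2-yl)carbamate | COCOc1cc(Cl)c([Si](C)(C)C)c(OC(=O)NC(C)C)c1CC=C(C)C | intermediate
28 | 3-chloro-5-(methoxymethoxy)-6-(3-methylbut-2-en-1-yl)-2-(trimethylsilyl)phenol | COCOc1cc(Cl)c([Si](C)(C)C)c(O)c1CC=C(C)C | intermediate (not isolated)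
29 | 3-chloro-5-(methoxymethoxy)-6-(3-methylbut-2-en-1-yl)-2-(trimethylsilyl)phenyl trifluoromethanesulfonate | COCOc1cc(Cl)c([Si](C)(C)C)c(OS(=O)(=O)C(F)(F)F)c1CC=C(C)C | intermediate
30 | 3-chloro-5-(methoxymethoxy)-6-(3-methylbut-2-en-1-yl)benzyne (triple bond between the former C–Si and C–OTf carbons) | COCOC1=C(CC=C(C)C)C#CC(Cl)=C1 | intermediate (not isolated)
31 | caesium salt of the C4 tetrahedral adduct of 32 (C4 carries O− and N(OMe)Me; C4 configuration undefined) | C=C(C)[C@H](O[Si](C)(C)C(C)(C)C)Cc1cc([C@@H]2CC([O-])(N(C)OC)c3c(Cl)cc(OCOC)c(CC=C(C)C)c3O2)cc2c1OC(C)(C)C=C2.[Cs+] | intermediate (not isolated)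
32 | (2S)-2-{8-[(2R)-2-{[tert-butyl(dimethyl)silyl]oxy}-3-methylbut-3-en-1-yl]-2,2-dimethyl-2H-chromen-6-yl}-5-chloro-7-(methoxymethoxy)-8-(3-methylbut-2-en-1-yl)-2,3-dihydro-4H-chromen-4-one | C=C(C)[C@H](O[Si](C)(C)C(C)(C)C)Cc1cc([C@@H]2CC(=O)c3c(Cl)cc(OCOC)c(CC=C(C)C)c3O2)cc2c1OC(C)(C)C=C2 | intermediate
33 | (2S)-2-{8-[(2R)-2-{[tert-butyl(dimethyl)silyl]oxy}-3-methylbut-3-en-1-yl]-2,2-dimethyl-2H-chromen-6-yl}-7-(methoxymethoxy)-8-(3-methylbut-2-en-1-yl)-2,3-dihydro-4H-chromen-4-one | C=C(C)[C@H](O[Si](C)(C)C(C)(C)C)Cc1cc([C@@H]2CC(=O)c3ccc(OCOC)c(CC=C(C)C)c3O2)cc2c1OC(C)(C)C=C2 | intermediate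
34 | (2S)-7-hydroxy-2-{8-[(2R)-2-hydroxy-3-methylbut-3-en-1-yl]-2,2-dimethyl-2H-chromen-6-yl}-8-(3-methylbut-2-en-1-yl)-2,3-dihydro-4H-chromen-4-one | C=C(C)[C@H](O)Cc1cc([C@@H]2CC(=O)c3ccc(O)c(CC=C(C)C)c3O2)cc2c1OC(C)(C)C=C2 | target

**Step count and risks**

Total step count: 17. Longest linear sequence: 12 steps (steps 1–9, then 15–17); the ring A branch (steps 10–14) joins at step 15.

Steps most likely to fail:

1. Step 15. The aryl anion may be protonated, or may lose chloride, before it reaches the amide. The free caesium alkoxide may fragment by retro-aldol cleavage. The alkoxide may add at the wrong aryne carbon. The fallback uses known chemistry, sets out from 13 and 23, and returns at 32. Ketone 13 is reduced with RuCl[(R,R)-TsDPEN](p-cymene) and HCO2H/Et3N to the (3R)-hydroxy Weinreb amide F1. Carbamate 23 is N-silylated and lithiated as in step 13 (through 24 and 25) and quenched with 1,2-dibromo-1,1,2,2-tetrachloroethane to the N-trimethylsilyl bromo carbamate F2. Aqueous NaHSO4 converts this to the bromo carbamate F3, and Et2NH/DBU frees the bromophenol F4. Mitsunobu etherification of F1 with F4 (PPh3, diisopropyl azodicarboxylate, toluene, 0 °C) should give, with inversion, the (S)-aryl ether F5. Bromine–lithium exchange (n-BuLi, THF, −100 °C) gives the aryllithium F6, which closes ring C by Parham cyclisation onto the Weinreb amide to the lithium tetrahedral adduct F7. Aqueous NH4Cl then releases 32.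

2. Step 16. The palladium hydride may isomerise or reduce the alkenes, or the amine may open the flavanone and erode C2. The fallback sets out from 32 and returns at 33 without any hydride donor. Miyaura borylation of 32 (Pd2(dba)3, XPhos, bis(pinacolato)diboron, KOAc, 1,4-dioxane, 80 °C) gives the 5-boryl flavanone F8. Protodeboronation (AcOH, aqueous THF, 50 °C) then gives 33.

3. Step 17. Acid may cyclise the C8 prenyl group onto the freed C7 phenol, or ionise or add methanol at the isopropenyl carbinol or the chromene. The fallback sets out from 33 and returns at 34 by two orthogonal, non-solvolytic cleavages. ZnBr2 and propane-1-thiol (CH2Cl2, 0 °C) remove only the methoxymethyl group to give the 7-hydroxy silyl ether F9. Buffered HF·pyridine (THF/pyridine, 0 °C) then removes the silyl group to give 34.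

**Further compounds**
F1 | step 15 | (3R)-3-{8-[(2R)-2-{[tert-butyl(dimethyl)silyl]oxy}-3-methylbut-3-en-1-yl]-2,2-dimethyl-2H-chromen-6-yl}-3-hydroxy-N-methoxy-N-methylpropanamide | CON(C)C(=O)C[C@@H](O)c1cc(C[C@@H](O[Si](C)(C)C(C)(C)C)C(C)=C)c2OC(C)(C)C=Cc2c1
F2 | step 15 | 2-bromo-3-chloro-5-(methoxymethoxy)-6-(3-methylbut-2-en-1-yl)phenyl N-(propan-2-yl)-N-(trimethylsilyl)carbamate (not isolated) | COCOc1cc(Cl)c(Br)c(OC(=O)N(C(C)C)[Si](C)(C)C)c1CC=C(C)C
F3 | step 15 | 2-bromo-3-chloro-5-(methoxymethoxy)-6-(3-methylbut-2-en-1-yl)phenyl N-(propan-2-yl)carbamate | COCOc1cc(Cl)c(Br)c(OC(=O)NC(C)C)c1CC=C(C)C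
F4 | step 15 | 2-bromo-3-chloro-5-(methoxymethoxy)-6-(3-methylbut-2-en-1-yl)phenol | COCOc1cc(Cl)c(Br)c(O)c1CC=C(C)C
F5 | step 15 | (3S)-3-[2-bromo-3-chloro-5-(methoxymethoxy)-6-(3-methylbut-2-en-1-yl)phenoxy]-3-{8-[(2R)-2-{[tert-butyl(dimethyl)silyl]oxy}-3-methylbut-3-en-1-yl]-2,2-dimethyl-2H-chromen-6-yl}-N-methoxy-N-methylpropanamide | CON(C)C(=O)C[C@H](Oc1c(Br)c(Cl)cc(OCOC)c1CC=C(C)C)c1cc(C[C@@H](O[Si](C)(C)C(C)(C)C)C(C)=C)c2OC(C)(C)C=Cc2c1
F6 | step 15 | aryllithium from F5 (lithium in place of bromine; not isolated) | CON(C)C(=O)C[C@H](Oc1c([Li])c(Cl)cc(OCOC)c1CC=C(C)C)c1cc(C[C@@H](O[Si](C)(C)C(C)(C)C)C(C)=C)c2OC(C)(C)C=Cc2c1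
F7 | step 15 | lithium salt of the C4 tetrahedral adduct of 32 (not isolated) | C=C(C)[C@H](O[Si](C)(C)C(C)(C)C)Cc1cc([C@@H]2CC([O-])(N(C)OC)c3c(Cl)cc(OCOC)c(CC=C(C)C)c3O2)cc2c1OC(C)(C)C=C2.[Li+]
F8 | step 16 | (2S)-2-{8-[(2R)-2-{[tert-butyl(dimethyl)silyl]oxy}-3-methylbut-3-en-1-yl]-2,2-dimethyl-2H-chromen-6-yl}-7-(methoxymethoxy)-8-(3-methylbut-2-en-1-yl)-5-(4,4,5,5-tetramethyl-1,3,2-dioxaborolan-2-yl)-2,3-dihydro-4H-chromen-4-one | C=C(C)[C@H](O[Si](C)(C)C(C)(C)C)Cc1cc([C@@H]2CC(=O)c3c(B4OC(C)(C)C(C)(C)O4)cc(OCOC)c(CC=C(C)C)c3O2)cc2c1OC(C)(C)C=C2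
F9 | step 17 | (2S)-2-{8-[(2R)-2-{[tert-butyl(dimethyl)silyl]oxy}-3-methylbut-3-en-1-yl]-2,2-dimethyl-2H-chromen-6-yl}-7-hydroxy-8-(3-methylbut-2-en-1-yl)-2,3-dihydro-4H-chromen-4-one | C=C(C)[C@H](O[Si](C)(C)C(C)(C)C)Cc1cc([C@@H]2CC(=O)c3ccc(O)c(CC=C(C)C)c3O2)cc2c1OC(C)(C)C=C2
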